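1. In a one-step world, E + D → Z, every D spent gives a Z, and Z is the whole of what is made. Here Z and L also take D, so I looked for what each spent D costs that share.

| flask | E | D | temperature | remark | time |
|---|---|---|---|---|---|
| oak | 0.33 M | 0.74 M | 25 °C | run made earlier |  |
| zeta | 0.33 M | 0.495 M |  | at 25 °C until 25 s, from then on at 85 °C | 2.0 min |
| delta | 1.0 M | 0.495 M |  | at 25 °C throughout | 2.0 min |

- oak (time / s: Z / %, L / %, J / %): 10.0: 45, 20, 5; 20.0: 42, 33, 10; 30.0: 31, 37, 19; 50.0: 25, 38, 29; 80.0: 23, 40, 37

(readings scatter by 2 percentage points)

- what was read earlier has a scatter of 2 percentage points, one standard deviation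
- steps thought possible: E + D -> Z; D + Z -> L; D + L -> J; D -> G
- the earlier runs do not show what temperature does; that part of a forecast is a guess

- the flask that ends with the higher share of Z in all that became Z or L or J, or "neither" when 2 percentage points or less lies between them (zeta / delta / neither)
- share of Z in all that became Z or L or J, zeta
- share of Z in all that became Z or L or J, delta

2. At first Z is absent, so neither Z nor L can take D yet. Each Z holds one D, each L 2, each J 3. At the first oak reading, D spent, counted as what Z, L and J hold, per E charged was 100 %, and the share of Z read 64.3 %.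

3. So I named the share tax, the share of Z lost per equivalent of D spent: 35.7 %, as a reading. At the last oak reading, 214 % spent gives 23.6 % by the tax, and 23.0 % was read.

4. Next, the end. Oak's E loss by its first reading, reckoned at D as charged, gives D a half-life by the step E + D of 4.26 s in delta, at E as charged. Even with E down at 0.505 M, that is 8.44 s, so 14.2 half-lives fit into the time. D, the limiting reagent of delta, should therefore fall to about 2.59 × 10⁻⁵ M.

5. Delta's 0.495 equivalents gave me 82.3 %. Zeta's 1.50 gave 46.4 % if heat changed nothing, but in zeta the heat came after 1.94 half-lives of D, reckoned at E as charged, and what it does was a guess.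

The forecast, seeing “a clean stepwise picture”, named delta, with 50 % for zeta and 83 % for delta.

Delta ended higher, at 82.7 % against 53.2 % for zeta. At 2.00 min delta held 0 % of its D and 58 % of its E.

    E + D → Z (k = 0.210 L mol⁻¹ s⁻¹, Ea = 57.0 kJ mol⁻¹)
    D + Z → L (k = 0.140 L mol⁻¹ s⁻¹, Ea = 40.0 kJ mol⁻¹)
    D + L → J (k = 0.100 L mol⁻¹ s⁻¹, Ea = 43.0 kJ mol⁻¹)
    D → G (k = 1.50 × 10⁻⁵ s⁻¹, Ea = 98.0 kJ mol⁻¹)
    (constants at 25 °C)

At the change of temperature zeta had spent 111 %, so the tax gave 60.4 %, and 59.4 % stood there. The neighbour of delta with 0.60 M of E had 0.825 equivalents, for which the tax gave 70.5 %, and that flask ended at 70.4 %.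

Readings and results stem from a simulated flask with made-up constants, and the scatter is random.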